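Decide first what you will stop following: freeze the target and carry one number. In the dusk run the target stays between 20.2 % and 22.6 % from 10.0 min to 60.0 min, while the isomer of the product climbs from 1.2 % to 7.5 %, so their ratio grows roughly in step with time.

| flask | solid substrate | reagent | remark | time |
|---|---|---|---|---|
| spring | 0.50 M | 1.05 equiv | run made earlier |  |
| dusk | 2 M | 1.05 equiv | run made earlier |  |
| winter | 1 M | 0.53 equiv | run made earlier |  |
| flask | 1.0 M | 1.05 equiv |  | 80 min |

- spring (time / min: isomer of the product / %, target / %): 5.00: 0.4, 7.6; 8.00: 0.2, 8.7; 15.0: 0.8, 9.0; 25.0: 1.0, 8.5; 40.0: 1.4, 8.0; 60.0: 2.8, 7.8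
- dusk (time / min: isomer of the product / %, target / %): 10.0: 1.2, 20.2; 20.0: 2.2, 21.1; 30.0: 3.7, 22.6; 40.0: 4.1, 21.8; 50.0: 6.0, 20.8; 60.0: 7.5, 20.9
- winter (time / min: isomer of the product / %, target / %): 12.0: 1.2, 8.2; 25.0: 0.9, 7.7; 40.0: 1.7, 7.7; 50.0: 2.3, 7.0; 60.0: 2.1, 7.2

(each reading ± 0.5 percentage points)

- solid, in amounts per volume of the solution: solid substrate
- the numbers in the tables scatter by 0.5 percentage points (one standard deviation)
- at the start none of the solid substrate is in solution

- ratio of isomer of the product to target at 40 s
- ratio of isomer of the product to target at 80 min
- which of isomer of the product and target there is more of at 80 min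

At 60.0 min that ratio reads 0.359 in spring, 0.359 in dusk and 0.292 in winter, and a scatter of 0.5 percentage points on an isomer reading, set against a winter target of 7.2 %, is of the size of that gap. My mean slope is 0.00561 /min. Multiply it by 80 min and you have the catch-up number, 0.449: the isomer as a fraction of the target. Below 1 the target leads, so in this flask I commit to the target.

Is one number enough? The same line gives 0.00374 at 40 s, but I cannot check it there: the earliest spring isomer reading, 0.4 %, lies within the scatter.

The forecast gives 0.01 at 40 s, above my line, and 0.45 at 80 min, saying “the target still leads”.

The flask gives 0.477 at 80 min against 0.449, with 13.0 % target and 6.19 % isomer, but 0.0150 at 40 s.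

    solid substrate ⇌ starting material, rate k1*(cs1 - [starting material]) while solid is left; crystals form when [starting material] > cs1 (solubility = 0.470 M, k = 0.00942 /s)
    starting material ⇌ dormant form (K = 4.20, k = 0.0304 /s)
    starting material + reagent ⇌ target (K = 0.970 /M, k = 0.00682 /M/s)
    starting material + reagent ⇌ isomer of the product (K = 42.1 /M, k = 9.24 × 10⁻⁵ /M/s)

In this flask, going forward into target alone, the starting material has a half-life of 1.7 min at 2.38 min, while the step between starting material + reagent and the isomer, by itself and counted both ways, relaxes with a half-life of 121 min at 80.0 min, far longer and longer than the run. This is kinetic against thermodynamic control seen early: between 40.0 min and 80.0 min the target goes from 13.7 % to 13.0 % as the isomer goes from 3.18 % to 6.19 %. At 2.5 M of solid substrate, the neighbour flask stands at an isomer-to-target ratio of 0.464 at 80 min, against the same 0.449.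

The data were generated by integration from invented constants, noise included.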